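Prostaglandin numbering is used (C1 carboxyl carbon, C8–C12 ring, C15 ketone). The cyclopentane carries oxygen on C9 and C11 on either side of the unsubstituted methylene C10, a cyclic aldol pattern, so the ring is disconnected at C10–C11. An acyclic gamma-nitro keto aldehyde, assembled by one organocatalytic Michael addition that sets C12, is closed by intramolecular Mukaiyama aldol addition of the methyl ketone (C9, C10) to the aldehyde (C11). This single operation forms the ring, sets C11 from C12, silylates O11 and, by loss of nitrous acid, leaves an exocyclic enone at C8. C8 and C9 are then relayed by substrate control, and both side chains are attached by olefination.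

Key step: step 4

Remark: TBS = tert-butyldimethylsilyl. The C12 descriptor is S in 7–22 and R in 23–27 only because the CIP priorities of its neighbours change; the spatial arrangement is the same throughout.

Step 1
Reactants: 1 methylglyoxal (40% in water); 2 nitromethane
Product: 3 3-hydroxy-4-nitrobutan-2-one (racemic)
Conditions: MeNO2 (excess), Et3N (10 mol%), THF/H2O, 0 °C → rt
Reagents that add atoms: none
Why: Henry (nitroaldol) addition in which the nitronate adds to the aldehyde carbon, far more electrophilic than the ketone; the racemic carbinol centre is destroyed in step 2.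

Step 2
Reactants: 3 3-hydroxy-4-nitrobutan-2-one
Product: 5 (E)-4-nitrobut-3-en-2-one, via mesylate 4 (not isolated)
Conditions: MsCl, Et3N, CH2Cl2, −20 → 0 °C
Reagents that add atoms: none
Why: Dehydration of the nitroaldol by mesylation and E1cB elimination, which should give the conjugated (E)-nitroalkene as the more stable isomer.

Step 3
Reactants: 5 (E)-4-nitrobut-3-en-2-one; 6 3-[(tert-butyldimethylsilyl)oxy]propanal
Product: 7 (2S,3R)-2-{[(TBS)oxy]methyl}-3-(nitromethyl)-4-oxopentanal
Conditions: 6 (1.5 equiv), (S)-2-[diphenyl(trimethylsilyloxy)methyl]pyrrolidine (10 mol%), 4-nitrophenol (10 mol%), toluene, 0 °C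
Reagents that add atoms: none
Why: Enamine-catalysed asymmetric Michael addition of an aldehyde to a nitroalkene, in which the (E)-enamine of 6, shielded on one face by the diphenyl(silyloxy)methyl group, attacks C8 (beta to the nitro group, the stronger acceptor) through the usual synclinal transition state; this should set C12 with the configuration of the target (S in 7) and C8 syn to it.

Step 4
Reactants: 7 (2S,3R)-2-{[(TBS)oxy]methyl}-3-(nitromethyl)-4-oxopentanal
Product: 10 (3S,4R)-4-[(TBS)oxy]-3-{[(TBS)oxy]methyl}-2-methylidenecyclopentan-1-one, via silyl enol ether 8 (not isolated), via nitro ketone 9 (not isolated)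
Conditions: TBSOTf (1.2 equiv), i-Pr2NEt (2.5 equiv), CH2Cl2, −78 → −20 °C; then Et3N, 0 °C → rt
Reagents that add atoms: tert-butyldimethylsilyl trifluoromethanesulfonate (TBSOTf), CC(C)(C)[Si](C)(C)OS(=O)(=O)C(F)(F)F
Why: TBSOTf/i-Pr2NEt enolises the methyl ketone softly at its unhindered methyl group (C10) to enol silane 8, the silyl triflate then activates the aldehyde, and C10 adds to C11 with transfer of the silyl group to O11, after which Et3N removes nitrous acid across C7–C8 (E1cB) from the beta-nitro ketone 9. The closest known reaction type is the one-pot silyl triflate/amine enol silane formation–Mukaiyama aldol addition, used here intramolecularly on a gamma-keto aldehyde. The cyclopentanone is closed in the 5-(enolendo)-exo-trig mode through an open transition state, the mode by which gamma-keto aldehydes cyclise to 3-oxygenated cyclopentanones. The new stereocentre C11 is controlled by C12: the silylated carbonyl oxygen should take the pseudo-equatorial position anti to the CH2OTBS group on the neighbouring carbon, which gives the 11,12-trans (11R) ether. The step needs site selectivity in the enolisation (C10 rather than C8–H or the aldehyde alpha-hydrogen at C12), and this rests on the steric accessibility of the methyl group under kinetic conditions at low temperature; enolisation towards C8 would only bring the nitrite loss forward and converge on 10. The C8 centre is erased on purpose, so that only C12 and C11 are carried into 10.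

Step 5
Reactants: 10 (3S,4R)-4-[(TBS)oxy]-3-{[(TBS)oxy]methyl}-2-methylidenecyclopentan-1-one; 11 vinylmagnesium bromide
Product: 14 (2R,3S,4R)-4-[(TBS)oxy]-3-{[(TBS)oxy]methyl}-2-(prop-2-en-1-yl)cyclopentan-1-one, via magnesium enolate 12 (not isolated), via C8 epimer 13 (not isolated)
Conditions: CH2=CHMgBr, CuBr·SMe2 (10 mol%), THF, −78 °C; then AcOH, −78 °C; then KOAc, MeOH, rt
Reagents that add atoms: none
Why: Copper-catalysed conjugate addition of the Grignard reagent to the unhindered exocyclic enone gives enolate 12, and protonation followed by enol-mediated equilibration (KOAc/MeOH) should place the allyl group at C8 trans to the C12 substituent, the thermodynamically preferred 2,3-trans ketone, so that C8 (R) is relayed from C12.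

Step 6
Reactants: 14 (2R,3S,4R)-4-[(TBS)oxy]-3-{[(TBS)oxy]methyl}-2-(prop-2-en-1-yl)cyclopentan-1-one
Product: 15 (1S,2R,3S,4R)-4-[(TBS)oxy]-3-{[(TBS)oxy]methyl}-2-(prop-2-en-1-yl)cyclopentan-1-ol
Conditions: LiBH(s-Bu)3, THF, −78 °C; then H2O
Reagents that add atoms: none
Why: Bulky-hydride ketone reduction in which LiBH(s-Bu)3 should attack the face opposite to the adjacent C8 allyl group and the C11 silyloxy group and so give the C9 alcohol cis to both (9S).

Step 7
Reactants: 15 (1S,2R,3S,4R)-4-[(TBS)oxy]-3-{[(TBS)oxy]methyl}-2-(prop-2-en-1-yl)cyclopentan-1-ol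
Product: 18 lactol (3aR,4S,5R,6aS)-5-[(TBS)oxy]-4-{[(TBS)oxy]methyl}hexahydro-2H-cyclopenta[b]furan-2-ol (anomer mixture), via ozonide 16 (not isolated), via hydroxy aldehyde 17 (not isolated)
Conditions: O3, CH2Cl2, −78 °C; then PPh3, −78 °C → rt
Reagents that add atoms: ozone, [O-][O+]=O
Why: Ozonolysis of the only alkene with reductive work-up removes the terminal carbon and gives the C6 aldehyde 17, which the cis C9 hydroxyl traps as the five-membered lactol without touching a ring stereocentre.

Step 8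
Reactants: 18 lactol; 19 (4-carboxybutyl)triphenylphosphonium bromide
Product: 21 (5Z)-7-[(1R,2S,3R,5S)-3-[(TBS)oxy]-2-{[(TBS)oxy]methyl}-5-hydroxycyclopentyl]hept-5-enoic acid, via ylide 20 (not isolated)
Conditions: 19 (3 equiv), KOt-Bu (6 equiv), THF, 0 °C; then 18, 0 °C → rt; aq HCl work-up
Reagents that add atoms: none
Why: Wittig olefination of the lactol through its open form 17 with a non-stabilised ylide under lithium-free conditions, which should give the (5Z)-alkene by kinetically controlled formation of the cis oxaphosphetane.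

Step 9
Reactants: 21 (5Z)-7-[(1R,2S,3R,5S)-3-[(TBS)oxy]-2-{[(TBS)oxy]methyl}-5-hydroxycyclopentyl]hept-5-enoic acid
Product: 22 (5Z)-7-[(1R,2S,3R,5S)-3-[(TBS)oxy]-5-hydroxy-2-(hydroxymethyl)cyclopentyl]hept-5-enoic acid
Conditions: HF·pyridine, pyridine, THF, 0 °C
Reagents that add atoms: none
Why: Chemoselective desilylation in which buffered HF·pyridine should cleave the primary silyl ether at C13 faster than the more hindered secondary ether at C11.

Step 10
Reactants: 22 (5Z)-7-[(1R,2S,3R,5S)-3-[(TBS)oxy]-5-hydroxy-2-(hydroxymethyl)cyclopentyl]hept-5-enoic acid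
Product: 23 (5Z)-7-[(1R,2R,3R,5S)-3-[(TBS)oxy]-2-formyl-5-hydroxycyclopentyl]hept-5-enoic acid
Conditions: TEMPO (10 mol%), PhI(OAc)2, CH2Cl2, rt
Reagents that add atoms: none
Why: Oxoammonium (TEMPO) oxidation, which should oxidise the primary alcohol selectively in the presence of the secondary C9 alcohol and, being non-basic, should not epimerise C12.

Step 11
Reactants: 23 (5Z)-7-[(1R,2R,3R,5S)-3-[(TBS)oxy]-2-formyl-5-hydroxycyclopentyl]hept-5-enoic acid; 24 dimethyl (2-oxoheptyl)phosphonate
Product: 26 (5Z)-7-[(1R,2R,3R,5S)-3-[(TBS)oxy]-5-hydroxy-2-[(1E)-3-oxooct-1-en-1-yl]cyclopentyl]hept-5-enoic acid, via lithiated phosphonate 25 (not isolated)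
Conditions: 24, LiCl, i-Pr2NEt (excess), MeCN, rt
Reagents that add atoms: none
Why: Horner–Wadsworth–Emmons olefination under mild LiCl/amine conditions, in which the stabilised phosphonate anion 25 should give the (13E)-enone and the weak base should spare the epimerisable beta-silyloxy aldehyde while the acid is carried as its carboxylate.

Step 12
Reactants: 26 (5Z)-7-[(1R,2R,3R,5S)-3-[(TBS)oxy]-5-hydroxy-2-[(1E)-3-oxooct-1-en-1-yl]cyclopentyl]hept-5-enoic acid
Product: 27 15-keto-PGF2alpha
Conditions: HF (48% aq), MeCN, 0 °C → rt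
Reagents that add atoms: none
Why: Acidic fluoride cleavage of the remaining secondary silyl ether, conditions under which the enone, the (5Z)-alkene and the cis-1,3-diol should be stable.

Compound list

1 | methylglyoxal (2-oxopropanal) | CC(=O)C=O | starting material
2 | nitromethane | C[N+](=O)[O-] | starting material
3 | 3-hydroxy-4-nitrobutan-2-one (racemic) | CC(=O)C(O)C[N+](=O)[O-] | intermediate
4 | 1-nitro-3-oxobutan-2-yl methanesulfonate (racemic) | CC(=O)C(OS(C)(=O)=O)C[N+](=O)[O-] | intermediate (not isolated)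
5 | (E)-4-nitrobut-3-en-2-one | CC(=O)/C=C/[N+](=O)[O-] | intermediate
6 | 3-[(tert-butyldimethylsilyl)oxy]propanal | CC(C)(C)[Si](C)(C)OCCC=O | starting material
7 | (2S,3R)-2-{[(TBS)oxy]methyl}-3-(nitromethyl)-4-oxopentanal | O=C[C@H](CO[Si](C)(C)C(C)(C)C)[C@@H](C(C)=O)C[N+](=O)[O-] | intermediate
8 | (2S,3R)-4-[(TBS)oxy]-2-{[(TBS)oxy]methyl}-3-(nitromethyl)pent-4-enal (silyl enol ether of 7) | O=C[C@H](CO[Si](C)(C)C(C)(C)C)[C@@H](C(=C)O[Si](C)(C)C(C)(C)C)C[N+](=O)[O-] | intermediate (not isolated)
9 | (2R,3S,4R)-4-[(TBS)oxy]-3-{[(TBS)oxy]methyl}-2-(nitromethyl)cyclopentan-1-one | CC(C)(C)[Si](C)(C)OC[C@@H]1[C@H](C[N+](=O)[O-])C(=O)C[C@H]1O[Si](C)(C)C(C)(C)C | intermediate (not isolated)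
10 | (3S,4R)-4-[(TBS)oxy]-3-{[(TBS)oxy]methyl}-2-methylidenecyclopentan-1-one | CC(C)(C)[Si](C)(C)OC[C@@H]1C(=C)C(=O)C[C@H]1O[Si](C)(C)C(C)(C)C | intermediate
11 | vinylmagnesium bromide | C=C[Mg]Br | starting material
12 | bromomagnesium enolate of 14 | C=CCC1=C(O[Mg]Br)C[C@@H](O[Si](C)(C)C(C)(C)C)[C@@H]1CO[Si](C)(C)C(C)(C)C | intermediate (not isolated)
13 | (2S,3S,4R)-4-[(TBS)oxy]-3-{[(TBS)oxy]methyl}-2-(prop-2-en-1-yl)cyclopentan-1-one (C8 epimer of 14) | CC(C)(C)[Si](C)(C)OC[C@@H]1[C@H](CC=C)C(=O)C[C@H]1O[Si](C)(C)C(C)(C)C | intermediate (not isolated)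
14 | (2R,3S,4R)-4-[(TBS)oxy]-3-{[(TBS)oxy]methyl}-2-(prop-2-en-1-yl)cyclopentan-1-one | CC(C)(C)[Si](C)(C)OC[C@@H]1[C@@H](CC=C)C(=O)C[C@H]1O[Si](C)(C)C(C)(C)C | intermediate
15 | (1S,2R,3S,4R)-4-[(TBS)oxy]-3-{[(TBS)oxy]methyl}-2-(prop-2-en-1-yl)cyclopentan-1-ol | CC(C)(C)[Si](C)(C)OC[C@@H]1[C@@H](CC=C)[C@@H](O)C[C@H]1O[Si](C)(C)C(C)(C)C | intermediate
16 | (1S,2R,3S,4R)-4-[(TBS)oxy]-3-{[(TBS)oxy]methyl}-2-[(1,2,4-trioxolan-3-yl)methyl]cyclopentan-1-ol (ozonide) | CC(C)(C)[Si](C)(C)OC[C@@H]1[C@@H](CC2OCOO2)[C@@H](O)C[C@H]1O[Si](C)(C)C(C)(C)C | intermediate (not isolated)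
17 | 2-[(1R,2S,3R,5S)-3-[(TBS)oxy]-2-{[(TBS)oxy]methyl}-5-hydroxycyclopentyl]acetaldehyde | CC(C)(C)[Si](C)(C)OC[C@@H]1[C@@H](CC=O)[C@@H](O)C[C@H]1O[Si](C)(C)C(C)(C)C | intermediate (not isolated)
18 | (3aR,4S,5R,6aS)-5-[(TBS)oxy]-4-{[(TBS)oxy]methyl}hexahydro-2H-cyclopenta[b]furan-2-ol (anomer mixture) | CC(C)(C)[Si](C)(C)OC[C@@H]1[C@H]2CC(O)O[C@H]2C[C@H]1O[Si](C)(C)C(C)(C)C | intermediate
19 | (4-carboxybutyl)triphenylphosphonium bromide | OC(=O)CCCC[P+](c1ccccc1)(c1ccccc1)c1ccccc1.[Br-] | starting material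
20 | potassium 5-(triphenyl-λ5-phosphanylidene)pentanoate (ylide) | [K+].[O-]C(=O)CCCC=P(c1ccccc1)(c1ccccc1)c1ccccc1 | intermediate (not isolated)
21 | (5Z)-7-[(1R,2S,3R,5S)-3-[(TBS)oxy]-2-{[(TBS)oxy]methyl}-5-hydroxycyclopentyl]hept-5-enoic acid | CC(C)(C)[Si](C)(C)OC[C@@H]1[C@@H](C/C=C\CCCC(=O)O)[C@@H](O)C[C@H]1O[Si](C)(C)C(C)(C)C | intermediate
22 | (5Z)-7-[(1R,2S,3R,5S)-3-[(TBS)oxy]-5-hydroxy-2-(hydroxymethyl)cyclopentyl]hept-5-enoic acid | OC[C@@H]1[C@@H](C/C=C\CCCC(=O)O)[C@@H](O)C[C@H]1O[Si](C)(C)C(C)(C)C | intermediate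
23 | (5Z)-7-[(1R,2R,3R,5S)-3-[(TBS)oxy]-2-formyl-5-hydroxycyclopentyl]hept-5-enoic acid | O=C[C@@H]1[C@@H](C/C=C\CCCC(=O)O)[C@@H](O)C[C@H]1O[Si](C)(C)C(C)(C)C | intermediate
24 | dimethyl (2-oxoheptyl)phosphonate | CCCCCC(=O)CP(=O)(OC)OC | starting material
25 | lithium salt of 24 (lithiated phosphonate) | [Li+].CCCCCC(=O)[CH-]P(=O)(OC)OC | intermediate (not isolated)
26 | (5Z)-7-[(1R,2R,3R,5S)-3-[(TBS)oxy]-5-hydroxy-2-[(1E)-3-oxooct-1-en-1-yl]cyclopentyl]hept-5-enoic acid | CCCCCC(=O)/C=C/[C@@H]1[C@@H](C/C=C\CCCC(=O)O)[C@@H](O)C[C@H]1O[Si](C)(C)C(C)(C)C | intermediate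
27 | 15-keto-PGF2alpha, (5Z)-7-[(1R,2R,3R,5S)-3,5-dihydroxy-2-[(1E)-3-oxooct-1-en-1-yl]cyclopentyl]hept-5-enoic acid | CCCCCC(=O)/C=C/[C@@H]1[C@@H](C/C=C\CCCC(=O)O)[C@@H](O)C[C@H]1O | target

Total step count: 12. Longest linear sequence: 12 steps (from 1 and 2 to 27).

Steps most likely to fail

Step 4 (key step). The soft enolisation may be unselective (enolisation of the aldehyde with loss of the C12 centre, O-silylation of the nitro group), or the facial selectivity of the ring closure may be poor. The fallback sets out from 5 and 6 and comes back to the route at 10; it installs the enol silane before the aldehyde exists. Compound 5 is silylated (TBSOTf, i-Pr2NEt, CH2Cl2, −78 °C) to tert-butyldimethyl{[(3E)-4-nitrobuta-1,3-dien-2-yl]oxy}silane F1. The catalyst of step 3 then adds 6 to F1 at the carbon beta to the nitro group and gives the enol silane aldehyde 8, now as an isolated compound. A Lewis acid alone (TBSOTf 10 mol%, 2,6-di-tert-butylpyridine, CH2Cl2, −78 °C) closes the same C10–C11 bond to 9 with silyl transfer to O11, and Et3N converts 9 into 10.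

Step 5. The exocyclic enone may oligomerise during isolation, the Grignard reagent may add to the carbonyl group, or the equilibration at C8 may stay incomplete. The fallback sets out from 9 and comes back at 18; it replaces the organometallic addition and the ozonolysis by a nitronate Michael addition and a Nef reaction. Step 4 is stopped before the Et3N stage and 9 is isolated. Stirring 9 in nitromethane 2 with DBU at 0 °C generates 10 in the flask and traps it reversibly, under thermodynamic control at C8, as (2R,3S,4R)-4-[(TBS)oxy]-3-{[(TBS)oxy]methyl}-2-(2-nitroethyl)cyclopentan-1-one F2. Excess LiBH(s-Bu)3 (THF, −78 °C) should give (1S,2R,3S,4R)-4-[(TBS)oxy]-3-{[(TBS)oxy]methyl}-2-(2-nitroethyl)cyclopentan-1-ol F3. A Nef reaction (NaOMe, MeOH; then O3, −78 °C; Me2S) converts the nitro-bearing carbon into the C6 aldehyde 17, which closes to lactol 18.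

Step 3. The doubly activated nitroalkene may be consumed by amine-induced oligomerisation before the enamine adds, so that conversion and selectivity fall. The fallback sets out from 3 and comes back at 7; it avoids the isolated nitroalkene. Compound 3 is acetylated (Ac2O, cat. H2SO4, 0 °C) to 1-nitro-3-oxobutan-2-yl acetate F4, a storable precursor that replaces step 2. F4, 6, the catalyst of step 3 and N-methylmorpholine (1 equiv) in toluene at 0 °C release 5 slowly by loss of acetic acid, so that its stationary concentration stays low, and the enamine traps it as 7.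

Further compounds

F1 | step 4 | tert-butyldimethyl{[(3E)-4-nitrobuta-1,3-dien-2-yl]oxy}silane | C=C(O[Si](C)(C)C(C)(C)C)/C=C/[N+](=O)[O-]
F2 | step 5 | (2R,3S,4R)-4-[(TBS)oxy]-3-{[(TBS)oxy]methyl}-2-(2-nitroethyl)cyclopentan-1-one | CC(C)(C)[Si](C)(C)OC[C@@H]1[C@@H](CC[N+](=O)[O-])C(=O)C[C@H]1O[Si](C)(C)C(C)(C)C
F3 | step 5 | (1S,2R,3S,4R)-4-[(TBS)oxy]-3-{[(TBS)oxy]methyl}-2-(2-nitroethyl)cyclopentan-1-ol | CC(C)(C)[Si](C)(C)OC[C@@H]1[C@@H](CC[N+](=O)[O-])[C@@H](O)C[C@H]1O[Si](C)(C)C(C)(C)C
F4 | step 3 | 1-nitro-3-oxobutan-2-yl acetate (racemic) | CC(=O)OC(C[N+](=O)[O-])C(C)=O
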